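**Retrosynthetic overview**

1. Ring C is cut at C2–C1' (asymmetric conjugate arylation of a chromone, which sets C2). The chromone is cut at C4a–C4 (ortho-lithiation and acetylation of ring A) and at O1–C2 (enaminone closure).
2. The strategy rests on one feature of the side chain: the carbinol carbon C3'' is 1,5-related to O7 through C7, C6, C1'' and C2''. O7 and C3'' can therefore be tied as the ester of a six-membered lactone (a 3,4-dihydrocoumarin fused at C6–C7 of ring A). MeMgBr later turns that C=O into CMe2OH and gives back O7–H.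
3. Key disconnection: the lactone is split at C1''–C2'' and O7–C3'' into the ring A ortho-quinone methide (from a 2-(tosylmethyl)phenol) and a chiral catalyst-bound enolate of 5-methylhex-4-enoic acid. This formal (4+2) sets C2''.
4. Building blocks: the sulfone from 5-methoxyresorcinol (four steps), the acid by Johnson–Claisen rearrangement (two steps), and the ring B boronic acid from 4-bromoresorcinol (two steps).
5. Ring order: rings A and B are bought. The temporary lactone ring forms in step 7 and is opened in step 8. The pyranone ring C forms in step 12 and becomes the flavanone in step 15.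

Key step: step 7

Remark on locants: flavanone numbering is used (O1, C2 to C8a, ring B primed, O7 on C7); the side chain is C1'' (benzylic CH2), C2'' (stereocentre), C3'' (carbinol carbon).

Remark on catalyst antipodes: the antipodes in steps 7 and 15 are assigned from face-shielding models, not from a verified precedent on this substrate. The configuration of 14 and of 28 is to be confirmed, and the mirror-image catalyst is used if the sense proves opposite.

**Route**

Step 1
Reactants: 1 5-methoxyresorcinol
Product: 3 2,4-dihydroxy-6-methoxybenzaldehyde, via iminium chloride 2 (not isolated)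
Conditions: POCl3 (1.2 equiv), DMF, MeCN, 0 °C to rt; then H2O, 50 °C
Reagents that add atoms: N,N-dimethylformamide, CN(C)C=O; water, O
Why: Vilsmeier–Haack formylation, in which the chloroiminium ion attacks a ring carbon para to one hydroxyl and ortho to the methoxy group (two equivalent sites against one between the hydroxyls) and water hydrolyses 2; the 2,6-dihydroxy-4-methoxy isomer expected as the minor product is removed by crystallisation or chromatography.

Step 2
Reactants: 3 2,4-dihydroxy-6-methoxybenzaldehyde
Product: 4 2-hydroxy-6-methoxy-4-(methoxymethoxy)benzaldehyde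
Conditions: MOMCl (1.05 equiv), iPr2NEt, CH2Cl2, 0 °C
Reagents that add atoms: chloromethyl methyl ether, COCCl
Why: Williamson-type O-alkylation that should take only the 4-hydroxyl, because the 2-hydroxyl is held in a hydrogen bond to the aldehyde and is the less nucleophilic of the two.

Step 3
Reactants: 4 2-hydroxy-6-methoxy-4-(methoxymethoxy)benzaldehyde
Product: 5 2-(hydroxymethyl)-3-methoxy-5-(methoxymethoxy)phenol
Conditions: NaBH4, THF/MeOH, 0 °C, short reaction time; crude 5 used at once
Reagents that add atoms: none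
Why: Borohydride reduction of the aldehyde, kept cold and brief so that the electron-rich salicyl alcohol does not lose hydroxide to a quinone methide and get reduced further to the cresol.

Step 4
Reactants: 5 2-(hydroxymethyl)-3-methoxy-5-(methoxymethoxy)phenol
Product: 6 3-methoxy-5-(methoxymethoxy)-2-(tosylmethyl)phenol
Conditions: p-TolSO2H (2 equiv, freshly liberated from its sodium salt), CH2Cl2, rt
Reagents that add atoms: 4-methylbenzenesulfinic acid, Cc1ccc(S(=O)O)cc1
Why: Acid-promoted SN1-type substitution, in which the benzylic alcohol, activated by three ring oxygens, ionises under the mild acidity of the sulfinic acid and is captured at sulfur to give the stable, crystalline sulfone, the usual precursor of base-triggered ortho-quinone methides; the aryl MOM ether should survive this weak acid in an aprotic solvent.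

Step 5
Reactants: 7 2-methylbut-3-en-2-ol; 8 triethyl orthoacetate
Product: 10 ethyl 5-methylhex-4-enoate, via ketene acetal 9 (not isolated)
Conditions: EtCO2H (cat.), 140 °C, EtOH distilled off
Reagents that add atoms: none
Why: Johnson–Claisen rearrangement, in which the mixed ketene acetal 9 of the tertiary allylic alcohol undergoes a [3,3]-sigmatropic shift that forms the C2–C3 bond of the ester and the trisubstituted alkene.

Step 6
Reactants: 10 ethyl 5-methylhex-4-enoate
Product: 11 5-methylhex-4-enoic acid
Conditions: LiOH·H2O, THF/H2O, rt; then cold aq. HCl to pH 3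
Reagents that add atoms: lithium hydroxide, [Li+].[OH-]
Why: Ester saponification, with a brief cold acidification so that the unsaturated acid does not lactonise onto the trisubstituted alkene.

Step 7
Reactants: 6 3-methoxy-5-(methoxymethoxy)-2-(tosylmethyl)phenol; 11 5-methylhex-4-enoic acid
Product: 14 (3S)-5-methoxy-7-(methoxymethoxy)-3-(3-methylbut-2-en-1-yl)-3,4-dihydro-2H-chromen-2-one, via acyl imidazole 12 (not isolated), via ortho-quinone methide 13 (not isolated)
Conditions: 11 (1.6 equiv), 1,1'-carbonyldiimidazole (1.5 equiv), THF, rt, 1 h; this solution then added to 6 (1.0 equiv), (5aR,10bS)-2-mesityl-5a,10b-dihydro-4H,6H-indeno[2,1-b][1,2,4]triazolo[4,3-d][1,4]oxazin-2-ium tetrafluoroborate (15 mol %), Cs2CO3 (2.0 equiv), 4 Å MS, THF, 0 °C to rt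
Reagents that add atoms: none
Why: Carbonate frees the carbene, which is acylated by 12 and deprotonated at the α-carbon to a (Z)-azolium enolate, while the phenoxide of 6 expels p-toluenesulfinate to give 13; the enolate α-carbon adds to the methide CH2 (Michael addition, C1''–C2'') and the phenoxide so formed attacks the acyl azolium carbonyl, which makes the O7–C3'' bond and releases the carbene. The closest known reaction type is the carbene-catalysed formal (4+2) annulation of azolium enolates, made from acyl imidazoles or from carboxylic acids activated in the flask, with transient ortho-quinone methides that are unsubstituted at the methide carbon, which gives 3-substituted 3,4-dihydrocoumarins; an azolium enolate is chosen because an acyl ammonium with only an α-alkyl group is not enolised reliably. The single ring closed is the six-membered lactone, formed by 6-exo-trig O-acylation after the C–C bond. The new stereocentre (C3 of 14, later C2'') is set in the C–C bond formation by the aminoindanol-derived backbone of the catalyst, which shields one face of the planar enolate so that the methide adds to the other; the (5aR,10bS) salt is assigned to the (3S) product on this model. The step needs regiocontrol, chemoselectivity and configurational stability: the CH2 of the sulfone between OMe and OH fixes attachment at the future C6, the MOM cap on the para oxygen leaves only the ortho phenol able to form a quinone methide and to lactonise, slow heterogeneous release of 13 by Cs2CO3 with reversible re-addition of sulfinate should keep its concentration low enough to suppress dimerisation and N-benzylation of imidazole, and the α-alkyl lactone is much less acidic than the α-aryl lactones for which the annulation is established.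

Step 8
Reactants: 14 (3S)-5-methoxy-7-(methoxymethoxy)-3-(3-methylbut-2-en-1-yl)-3,4-dihydro-2H-chromen-2-one
Product: 16 2-[(2S)-2-(2-hydroxypropan-2-yl)-5-methylhex-4-en-1-yl]-3-methoxy-5-(methoxymethoxy)phenol, via methyl ketone 15 (not isolated)
Conditions: MeMgBr (4 equiv), THF, −78 °C to 0 °C; aq. NH4Cl
Reagents that add atoms: methylmagnesium bromide, C[Mg]Br
Why: Grignard double addition to an aryl ester, in which the first methyl expels the phenoxide and gives ketone 15 and the second adds to 15 faster than to the lactone, so that the carbinol and the free O7–H appear in one operation; the weakly basic reagent at low temperature should leave the α-stereocentre untouched.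

Step 9
Reactants: 16 2-[(2S)-2-(2-hydroxypropan-2-yl)-5-methylhex-4-en-1-yl]-3-methoxy-5-(methoxymethoxy)phenol
Product: 17 (3S)-3-{[2-methoxy-4-(methoxymethoxy)-6-(triisopropylsilyloxy)phenyl]methyl}-2,6-dimethylhept-5-en-2-ol
Conditions: TIPSCl (1.3 equiv), imidazole, DMF, rt
Reagents that add atoms: chlorotriisopropylsilane, CC(C)[Si](Cl)(C(C)C)C(C)C
Why: Silylation of the phenol only, since the tertiary alcohol does not react with a bulky silyl chloride under imidazole catalysis; the triisopropylsilyl group is chosen because it neither coordinates lithium nor leaves room next to it.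

Step 10
Reactants: 17 (3S)-3-{[2-methoxy-4-(methoxymethoxy)-6-(triisopropylsilyloxy)phenyl]methyl}-2,6-dimethylhept-5-en-2-ol
Product: 19 1-[3-{(2S)-2-(2-hydroxypropan-2-yl)-5-methylhex-4-en-1-yl}-2-methoxy-6-(methoxymethoxy)-4-(triisopropylsilyloxy)phenyl]ethan-1-one, via aryllithium 18 (not isolated)
Conditions: n-BuLi (2.3 equiv), TMEDA, THF, −78 °C to 0 °C; then MeC(O)N(OMe)Me (3 equiv), −78 °C to rt; aq. NH4Cl
Reagents that add atoms: N-methoxy-N-methylacetamide, CON(C)C(C)=O
Why: Directed ortho-metalation, in which the first equivalent of base forms the lithium alkoxide and the second removes the ring hydrogen between the OMOM and OMe groups, which chelate lithium together, whereas the other position ortho to OMOM is flanked by the bulky, non-coordinating silyl ether; acylation of 18 with the N-methoxy-N-methyl amide stops at the ketone.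

Step 11
Reactants: 19 1-[3-{(2S)-2-(2-hydroxypropan-2-yl)-5-methylhex-4-en-1-yl}-2-methoxy-6-(methoxymethoxy)-4-(triisopropylsilyloxy)phenyl]ethan-1-one
Product: 20 1-[6-hydroxy-3-{(2S)-2-(2-hydroxypropan-2-yl)-5-methylhex-4-en-1-yl}-2-methoxy-4-(triisopropylsilyloxy)phenyl]ethan-1-one
Conditions: HCl (0.5 M in MeOH), THF, 0 °C to rt
Reagents that add atoms: none
Why: Acid-catalysed acetal exchange that is especially easy for a MOM ether ortho to a ketone (the phenol set free is hydrogen-bonded to the carbonyl), so dilute acid at room temperature should suffice and spare the aryl silyl ether, the alkene and the carbinol, which cannot close to a chroman while O7 is silylated.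

Step 12
Reactants: 20 1-[6-hydroxy-3-{(2S)-2-(2-hydroxypropan-2-yl)-5-methylhex-4-en-1-yl}-2-methoxy-4-(triisopropylsilyloxy)phenyl]ethan-1-one
Product: 22 6-[(2S)-2-(2-hydroxypropan-2-yl)-5-methylhex-4-en-1-yl]-5-methoxy-7-(triisopropylsilyloxy)-4H-chromen-4-one, via enaminone 21 (not isolated)
Conditions: Me2NCH(OMe)2 (3 equiv), toluene, 90 °C; evaporate; then 1 M aq. HCl, CH2Cl2, rt
Reagents that add atoms: N,N-dimethylformamide dimethyl acetal, COC(OC)N(C)C
Why: Enaminone route to chromones, in which the methyl ketone condenses with the amide acetal to 21 and, on mild acid treatment, the ortho phenol adds to the β-carbon (6-endo-trig) and dimethylamine is lost to give the pyranone ring.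

Step 13
Reactants: 23 4-bromoresorcinol
Product: 24 1-bromo-2,4-bis(methoxymethoxy)benzene
Conditions: MOMCl (2.5 equiv), iPr2NEt, CH2Cl2, 0 °C to rt
Reagents that add atoms: chloromethyl methyl ether, COCCl
Why: Twofold O-alkylation of the phenols (Williamson-type), giving ethers that tolerate the organolithium and the rhodium chemistry that follow.

Step 14
Reactants: 24 1-bromo-2,4-bis(methoxymethoxy)benzene
Product: 27 [2,4-bis(methoxymethoxy)phenyl]boronic acid, via aryllithium 25 (not isolated), via lithium borate 26 (not isolated)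
Conditions: n-BuLi (1.05 equiv), THF, −78 °C; B(OiPr)3 (1.5 equiv), −78 °C to rt; aq. NH4Cl
Reagents that add atoms: triisopropyl borate, CC(C)OB(OC(C)C)OC(C)C; water, O
Why: Bromine–lithium exchange followed by borylation with a trialkyl borate and hydrolysis of borate 26 under a weakly acidic quench that leaves the MOM ethers in place.

Step 15
Reactants: 22 6-[(2S)-2-(2-hydroxypropan-2-yl)-5-methylhex-4-en-1-yl]-5-methoxy-7-(triisopropylsilyloxy)-4H-chromen-4-one; 27 [2,4-bis(methoxymethoxy)phenyl]boronic acid
Product: 28 (2S)-2-[2,4-bis(methoxymethoxy)phenyl]-6-[(2S)-2-(2-hydroxypropan-2-yl)-5-methylhex-4-en-1-yl]-5-methoxy-7-(triisopropylsilyloxy)-2,3-dihydro-4H-chromen-4-one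
Conditions: [RhCl(C2H4)2]2 (3 mol %), (1S,4S)-2,5-diphenylbicyclo[2.2.2]octa-2,5-diene (6.6 mol %), aq. KOH (10 mol %), 27 (3 equiv, in portions), toluene/H2O 10:1, 40 °C
Reagents that add atoms: none
Why: Rhodium-catalysed asymmetric 1,4-addition of an arylboronic acid to a chromone (Hayashi–Miyaura reaction), in which the aryl group passes from boron to the hydroxo rhodium diene complex, the C2=C3 bond inserts on the face left open by the C2-symmetric diene and water protonates the rhodium enolate; C2 is thus set by the ligand (the (S,S) antipode is assigned to (2S) by analogy with the sense for cyclic enones), the remote C2'' centre has no say, and excess 27 offsets protodeboronation of the ortho-alkoxy boronic acid.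

Step 16
Reactants: 28 (2S)-2-[2,4-bis(methoxymethoxy)phenyl]-6-[(2S)-2-(2-hydroxypropan-2-yl)-5-methylhex-4-en-1-yl]-5-methoxy-7-(triisopropylsilyloxy)-2,3-dihydro-4H-chromen-4-one
Product: 30 (2S)-2-(2,4-dihydroxyphenyl)-7-hydroxy-6-[(2S)-2-(2-hydroxypropan-2-yl)-5-methylhex-4-en-1-yl]-5-methoxy-2,3-dihydro-4H-chromen-4-one, via silyl ether 29 (not isolated)
Conditions: TMSOTf (8 equiv), 2,2'-bipyridyl (12 equiv), CH2Cl2, 0 °C to rt; then TBAF/AcOH (1:1, 10 equiv), THF, 0 °C to rt; aqueous work-up
Reagents that add atoms: none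
Why: Silyl triflate/bipyridyl cleavage of aromatic MOM ethers followed by fluoride desilylation, in which the triflate buffered by bipyridyl turns both MOM ethers into trimethylsilyl ethers and silylates the carbinol (29), and buffered fluoride then cleaves every O–Si bond, so that O7–H is freed only under non-acidic conditions where the carbinol cannot close to a chroman and ring C is not opened by base.

**Compound list**

1 | 5-methoxyresorcinol | COc1cc(O)cc(O)c1 | starting material
2 | (2,4-dihydroxy-6-methoxybenzylidene)dimethyliminium chloride | COc1cc(O)cc(O)c1C=[N+](C)C.[Cl-] | intermediate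
3 | 2,4-dihydroxy-6-methoxybenzaldehyde | COc1cc(O)cc(O)c1C=O | intermediate
4 | 2-hydroxy-6-methoxy-4-(methoxymethoxy)benzaldehyde | COCOc1cc(O)c(C=O)c(OC)c1 | intermediate
5 | 2-(hydroxymethyl)-3-methoxy-5-(methoxymethoxy)phenol | COCOc1cc(O)c(CO)c(OC)c1 | intermediate
6 | 3-methoxy-5-(methoxymethoxy)-2-(tosylmethyl)phenol | COc1cc(OCOC)cc(O)c1CS(=O)(=O)c1ccc(C)cc1 | intermediate
7 | 2-methylbut-3-en-2-ol | CC(C)(O)C=C | starting material
8 | triethyl orthoacetate | CCOC(C)(OCC)OCC | starting material
9 | 3-[(1-ethoxyethenyl)oxy]-3-methylbut-1-ene (ketene acetal) | C=C(OCC)OC(C)(C)C=C | intermediate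
10 | ethyl 5-methylhex-4-enoate | CCOC(=O)CCC=C(C)C | intermediate
11 | 5-methylhex-4-enoic acid | CC(C)=CCCC(=O)O | intermediate
12 | 1-(1H-imidazol-1-yl)-5-methylhex-4-en-1-one | CC(C)=CCCC(=O)n1ccnc1 | intermediate
13 | 5-methoxy-3-(methoxymethoxy)-6-methylidenecyclohexa-2,4-dien-1-one (ortho-quinone methide) | C=C1C(=O)C=C(OCOC)C=C1OC | intermediate
14 | (3S)-5-methoxy-7-(methoxymethoxy)-3-(3-methylbut-2-en-1-yl)-3,4-dihydro-2H-chromen-2-one | COc1cc(OCOC)cc2c1C[C@H](CC=C(C)C)C(=O)O2 | intermediate
15 | (3S)-3-{[2-hydroxy-6-methoxy-4-(methoxymethoxy)phenyl]methyl}-6-methylhept-5-en-2-one | COc1cc(OCOC)cc(O)c1C[C@H](CC=C(C)C)C(C)=O | intermediate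
16 | 2-[(2S)-2-(2-hydroxypropan-2-yl)-5-methylhex-4-en-1-yl]-3-methoxy-5-(methoxymethoxy)phenol | COc1cc(OCOC)cc(O)c1C[C@H](CC=C(C)C)C(C)(C)O | intermediate
17 | (3S)-3-{[2-methoxy-4-(methoxymethoxy)-6-(triisopropylsilyloxy)phenyl]methyl}-2,6-dimethylhept-5-en-2-ol | COc1cc(OCOC)cc(O[Si](C(C)C)(C(C)C)C(C)C)c1C[C@H](CC=C(C)C)C(C)(C)O | intermediate
18 | dilithio derivative of 17 (lithium alkoxide, aryllithium at the carbon between OMe and OMOM) | [Li]c1c(OC)c(C[C@H](CC=C(C)C)C(C)(C)O[Li])c(O[Si](C(C)C)(C(C)C)C(C)C)cc1OCOC | intermediate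
19 | 1-[3-{(2S)-2-(2-hydroxypropan-2-yl)-5-methylhex-4-en-1-yl}-2-methoxy-6-(methoxymethoxy)-4-(triisopropylsilyloxy)phenyl]ethan-1-one | COc1c(C(C)=O)c(OCOC)cc(O[Si](C(C)C)(C(C)C)C(C)C)c1C[C@H](CC=C(C)C)C(C)(C)O | intermediate
20 | 1-[6-hydroxy-3-{(2S)-2-(2-hydroxypropan-2-yl)-5-methylhex-4-en-1-yl}-2-methoxy-4-(triisopropylsilyloxy)phenyl]ethan-1-one | COc1c(C(C)=O)c(O)cc(O[Si](C(C)C)(C(C)C)C(C)C)c1C[C@H](CC=C(C)C)C(C)(C)O | intermediate
21 | (2E)-3-(dimethylamino)-1-[6-hydroxy-3-{(2S)-2-(2-hydroxypropan-2-yl)-5-methylhex-4-en-1-yl}-2-methoxy-4-(triisopropylsilyloxy)phenyl]prop-2-en-1-one | COc1c(C(=O)/C=C/N(C)C)c(O)cc(O[Si](C(C)C)(C(C)C)C(C)C)c1C[C@H](CC=C(C)C)C(C)(C)O | intermediate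
22 | 6-[(2S)-2-(2-hydroxypropan-2-yl)-5-methylhex-4-en-1-yl]-5-methoxy-7-(triisopropylsilyloxy)-4H-chromen-4-one | COc1c(C[C@H](CC=C(C)C)C(C)(C)O)c(O[Si](C(C)C)(C(C)C)C(C)C)cc2occc(=O)c12 | intermediate
23 | 4-bromoresorcinol | Oc1ccc(Br)c(O)c1 | starting material
24 | 1-bromo-2,4-bis(methoxymethoxy)benzene | COCOc1ccc(Br)c(OCOC)c1 | intermediate
25 | [2,4-bis(methoxymethoxy)phenyl]lithium | [Li]c1ccc(OCOC)cc1OCOC | intermediate
26 | lithium [2,4-bis(methoxymethoxy)phenyl]tri(propan-2-yloxy)borate | [Li+].CC(C)O[B-](OC(C)C)(OC(C)C)c1ccc(OCOC)cc1OCOC | intermediate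
27 | [2,4-bis(methoxymethoxy)phenyl]boronic acid | COCOc1ccc(B(O)O)c(OCOC)c1 | intermediate
28 | (2S)-2-[2,4-bis(methoxymethoxy)phenyl]-6-[(2S)-2-(2-hydroxypropan-2-yl)-5-methylhex-4-en-1-yl]-5-methoxy-7-(triisopropylsilyloxy)-2,3-dihydro-4H-chromen-4-one | COc1c(C[C@H](CC=C(C)C)C(C)(C)O)c(O[Si](C(C)C)(C(C)C)C(C)C)cc2c1C(=O)C[C@@H](c1ccc(OCOC)cc1OCOC)O2 | intermediate
29 | (2S)-2-[2,4-bis(trimethylsilyloxy)phenyl]-5-methoxy-6-[(2S)-5-methyl-2-{2-(trimethylsilyloxy)propan-2-yl}hex-4-en-1-yl]-7-(triisopropylsilyloxy)-2,3-dihydro-4H-chromen-4-one | COc1c(C[C@H](CC=C(C)C)C(C)(C)O[Si](C)(C)C)c(O[Si](C(C)C)(C(C)C)C(C)C)cc2c1C(=O)C[C@@H](c1ccc(O[Si](C)(C)C)cc1O[Si](C)(C)C)O2 | intermediate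
30 | (2S)-2-(2,4-dihydroxyphenyl)-7-hydroxy-6-[(2S)-2-(2-hydroxypropan-2-yl)-5-methylhex-4-en-1-yl]-5-methoxy-2,3-dihydro-4H-chromen-4-one | COc1c(C[C@H](CC=C(C)C)C(C)(C)O)c(O)cc2c1C(=O)C[C@@H](c1ccc(O)cc1O)O2 | target

**Step count and risk**

Total steps: 16. Longest linear sequence: 12 steps (steps 1 to 4, 7 to 12, 15 and 16).

Steps most likely to fail:

1. Step 7. The transient ortho-quinone methide may dimerise or be captured by imidazole before the enolate reaches it, facial discrimination at the enolate may be insufficient, or the lactone α-carbon may epimerise under the basic conditions. The fallback sets out from aldehyde 4 and returns at lactone 14; it replaces catalyst control by an oxazolidinone auxiliary and makes the C2''–C3''' bond to the prenyl group instead of the C1''–C2'' bond. Aldehyde 4 is silylated (TIPSOTf, 2,6-lutidine, CH2Cl2) to 2-methoxy-4-(methoxymethoxy)-6-(triisopropylsilyloxy)benzaldehyde F1. Horner–Wadsworth–Emmons olefination with (4S)-4-benzyl-3-[(diethoxyphosphoryl)acetyl]-1,3-oxazolidin-2-one (NaH, THF) gives the (E)-acryloyl imide F2, and hydrogenation of the conjugated alkene (H2, Pd/C, EtOAc) gives the 3-arylpropanoyl imide F3. The sodium (Z)-enolate (NaHMDS, THF, −78 °C) is alkylated with prenyl bromide on the face away from the benzyl group of the auxiliary, which should give the (2S)-configured imide F4. TBAF in THF then frees the phenoxide, which displaces the oxazolidinone from the exocyclic carbonyl and closes 14.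

2. Step 15. Protodeboronation of the ortho-alkoxy arylboronic acid may outrun transmetalation, insertion into the electron-rich chromone may be sluggish, the pyranone ring may open under base, or the facial selectivity may be poor. The fallback sets out from ketone 20 and aryllithium 25 and returns at 28; it forms ring C without stereocontrol and then removes the wrong C2 epimer by kinetic resolution. Aryllithium 25 is quenched with DMF to give 2,4-bis(methoxymethoxy)benzaldehyde F5. Pyrrolidine-mediated condensation of 20 with F5 (EtOH, 60 °C) proceeds through the 2'-hydroxychalcone F6, which closes by oxa-Michael addition to a mixture of 28 and its (2R) epimer F7. Asymmetric transfer hydrogenation (RhCl(Cp*)(TsDPEN), using the TsDPEN antipode matched to the (2R) ketone, HCO2H/Et3N, EtOAc, rt) should reduce F7 to the cis-(2R,4R) flavan-4-ol F8 and leave 28, which is separated from the alcohol on silica.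

3. Step 16. The silyl triflate may cause heterolysis of the O1–C2 bond (epimerisation at C2 through the ring-opened cation) or ionisation of the tertiary carbinol during MOM cleavage. The fallback sets out from 23 and chromone 22 and returns at target 30; it replaces the acetal groups of ring B by silyl ethers so that buffered fluoride alone ends the synthesis. Bromide 23 is silylated (TBSCl, imidazole, DMF) to 4-bromo-1,3-bis(tert-butyldimethylsilyloxy)benzene F9. Miyaura borylation (Pd(dppf)Cl2, bis(pinacolato)diboron, KOAc, dioxane, 80 °C) gives the pinacol boronate F10; lithiation is avoided because an ortho-lithiated aryl silyl ether would suffer silyl migration from oxygen to carbon. Conjugate arylation of 22 with F10 under the catalyst of step 15 gives the bis(tert-butyldimethylsilyl) flavanone F11. TBAF/AcOH in THF then removes all three silyl groups and gives 30.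

**Further compounds**

F1 | step 7 | 2-methoxy-4-(methoxymethoxy)-6-(triisopropylsilyloxy)benzaldehyde | COCOc1cc(O[Si](C(C)C)(C(C)C)C(C)C)c(C=O)c(OC)c1
F2 | step 7 | (4S)-4-benzyl-3-[(2E)-3-{2-methoxy-4-(methoxymethoxy)-6-(triisopropylsilyloxy)phenyl}prop-2-enoyl]-1,3-oxazolidin-2-one | COCOc1cc(O[Si](C(C)C)(C(C)C)C(C)C)c(/C=C/C(=O)N2C(=O)OC[C@@H]2Cc2ccccc2)c(OC)c1
F3 | step 7 | (4S)-4-benzyl-3-[3-{2-methoxy-4-(methoxymethoxy)-6-(triisopropylsilyloxy)phenyl}propanoyl]-1,3-oxazolidin-2-one | COCOc1cc(O[Si](C(C)C)(C(C)C)C(C)C)c(CCC(=O)N2C(=O)OC[C@@H]2Cc2ccccc2)c(OC)c1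
F4 | step 7 | (4S)-4-benzyl-3-[(2S)-2-{[2-methoxy-4-(methoxymethoxy)-6-(triisopropylsilyloxy)phenyl]methyl}-5-methylhex-4-enoyl]-1,3-oxazolidin-2-one | COCOc1cc(O[Si](C(C)C)(C(C)C)C(C)C)c(C[C@H](CC=C(C)C)C(=O)N2C(=O)OC[C@@H]2Cc2ccccc2)c(OC)c1
F5 | step 15 | 2,4-bis(methoxymethoxy)benzaldehyde | COCOc1ccc(C=O)c(OCOC)c1
F6 | step 15 | (2E)-3-[2,4-bis(methoxymethoxy)phenyl]-1-[6-hydroxy-3-{(2S)-2-(2-hydroxypropan-2-yl)-5-methylhex-4-en-1-yl}-2-methoxy-4-(triisopropylsilyloxy)phenyl]prop-2-en-1-one | COc1c(C(=O)/C=C/c2ccc(OCOC)cc2OCOC)c(O)cc(O[Si](C(C)C)(C(C)C)C(C)C)c1C[C@H](CC=C(C)C)C(C)(C)O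
F7 | step 15 | (2R)-2-[2,4-bis(methoxymethoxy)phenyl]-6-[(2S)-2-(2-hydroxypropan-2-yl)-5-methylhex-4-en-1-yl]-5-methoxy-7-(triisopropylsilyloxy)-2,3-dihydro-4H-chromen-4-one | COc1c(C[C@H](CC=C(C)C)C(C)(C)O)c(O[Si](C(C)C)(C(C)C)C(C)C)cc2c1C(=O)C[C@H](c1ccc(OCOC)cc1OCOC)O2
F8 | step 15 | (2R,4R)-2-[2,4-bis(methoxymethoxy)phenyl]-6-[(2S)-2-(2-hydroxypropan-2-yl)-5-methylhex-4-en-1-yl]-5-methoxy-7-(triisopropylsilyloxy)-3,4-dihydro-2H-chromen-4-ol | COc1c(C[C@H](CC=C(C)C)C(C)(C)O)c(O[Si](C(C)C)(C(C)C)C(C)C)cc2c1[C@H](O)C[C@H](c1ccc(OCOC)cc1OCOC)O2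
F9 | step 16 | 4-bromo-1,3-bis(tert-butyldimethylsilyloxy)benzene | CC(C)(C)[Si](C)(C)Oc1ccc(Br)c(O[Si](C)(C)C(C)(C)C)c1
F10 | step 16 | 2-[2,4-bis(tert-butyldimethylsilyloxy)phenyl]-4,4,5,5-tetramethyl-1,3,2-dioxaborolane | CC(C)(C)[Si](C)(C)Oc1ccc(B2OC(C)(C)C(C)(C)O2)c(O[Si](C)(C)C(C)(C)C)c1
F11 | step 16 | (2S)-2-[2,4-bis(tert-butyldimethylsilyloxy)phenyl]-6-[(2S)-2-(2-hydroxypropan-2-yl)-5-methylhex-4-en-1-yl]-5-methoxy-7-(triisopropylsilyloxy)-2,3-dihydro-4H-chromen-4-one | COc1c(C[C@H](CC=C(C)C)C(C)(C)O)c(O[Si](C(C)C)(C(C)C)C(C)C)cc2c1C(=O)C[C@@H](c1ccc(O[Si](C)(C)C(C)(C)C)cc1O[Si](C)(C)C(C)(C)C)O2
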